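**Retrosynthetic overview**

1. Locants: ring A = resorcinol ring of the first dihydrofuran (ring O–C7a–C8a), its carbons counted from the one bearing C8b as position 1 (position 2 bears C8a, position 3 the ring oxygen, position 5 OH); C7b=C8b = alkene of the seven-membered ring; ring B = central arene, numbered as a benzofuran (O1, C2 = C7c, C3 = C8c, C3a, C4–OH, C5, C6, C7, C7a).
2. Late stage: global demethylation; ring-A dihydrofuran by enantioselective rhodium-carbene C–H insertion at C8a; seven-membered ring by benzyl-Grignard addition at C7b, dehydration and Friedel–Crafts acylation by ring A.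
3. Ring B is not carried through the route. It is condensed around a preformed oxolane enol ether (C3a–C4 by γ-acetylation, C7–C6–C5 by C-oxalylation and aldol aromatisation), so no substitution of a finished arene is needed.
4. Key disconnection: O1–C7a of the ring-B dihydrofuran, formed while C7a is still an alkyne carbon. The enabling feature is that C7a lies four atoms from the C2 carbinol oxygen (O1–C2–C3–C3a–C7a) and its neighbour C7 carries C7b, an sp2 carbon bearing the 4-hydroxyphenyl group. C7a≡C7–C7b(=O)Ar is therefore an ynone with C7a as β-carbon and C7b delivered by CO, and the 1,3-dioxygenation of ring B (O1, C4–OH) lets the ring be built afterwards from carbonyl units.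
5. Order of ring formation: ring-B dihydrofuran (step 4), ring B (step 6), temporary lactone (step 8), seven-membered ring (step 9), ring-A dihydrofuran (step 13).

Key step: step 4

Assumption: a ketoreductase giving the (1R,2S) alcohol is found by screening a commercial panel; if its sense is opposite, the other enzyme is used. Rh2(PTAD)4 is used as the enantiomer that delivers the (8aS) sense.

**Route**

Step 1
Reactants: 1 4'-methoxyacetophenone; 2 1-bromo-3,5-dimethoxybenzene
Product: 3 2-(3,5-dimethoxyphenyl)-1-(4-methoxyphenyl)ethan-1-one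
Conditions: Pd2(dba)3 (1 mol%), Xantphos (2.4 mol%), NaOt-Bu, THF, 70 °C, ketone in slight excess
Reagents that add atoms: none
Why: Palladium-catalysed ketone α-arylation (Buchwald–Hartwig type); the excess of methyl ketone and the wide-bite-angle bisphosphine should hold the coupling at mono-arylation.

Step 2
Reactants: 3 2-(3,5-dimethoxyphenyl)-1-(4-methoxyphenyl)ethan-1-one; 4 propargyl bromide
Product: 5 rac-2-(3,5-dimethoxyphenyl)-1-(4-methoxyphenyl)pent-4-yn-1-one
Conditions: KOt-Bu, THF, −78 °C; then 4, −78 → 0 °C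
Reagents that add atoms: none
Why: Enolate C-alkylation of the benzylic ketone CH2 with an SN2-active propargyl halide; the new stereocentre is racemic and configurationally labile, which step 3 exploits.

Step 3
Reactants: 5 rac-2-(3,5-dimethoxyphenyl)-1-(4-methoxyphenyl)pent-4-yn-1-one
Product: 6 (1R,2S)-2-(3,5-dimethoxyphenyl)-1-(4-methoxyphenyl)pent-4-yn-1-ol
Conditions: ketoreductase (NADPH-dependent, anti-selective panel enzyme), NADP+ (cat.), i-PrOH (15 vol%), DMSO (10 vol%), triethanolamine buffer pH 9.5, 35 °C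
Reagents that add atoms: none
Why: Enzymatic dynamic reductive kinetic resolution: the α-aryl ketone racemises by enolisation at pH 9.5 while the active site reduces only the (2S)-ketone on one carbonyl face, so the carbinol centre (R) and the neighbouring benzylic centre (S) are set together; this anti isomer is the one that Felkin-controlled hydride or transfer-hydrogenation catalysts should not favour.

Step 4
Reactants: 6 (1R,2S)-2-(3,5-dimethoxyphenyl)-1-(4-methoxyphenyl)pent-4-yn-1-ol; 7 4-iodoanisole
Product: 9 (E)-2-[(4S,5R)-4-(3,5-dimethoxyphenyl)-5-(4-methoxyphenyl)oxolan-2-ylidene]-1-(4-methoxyphenyl)ethan-1-one, via hydroxy ynone 8 (not isolated)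
Conditions: CO (1 atm), PdCl2(PPh3)2 (2 mol%), CuI (1 mol%), Et3N, THF, 25 °C; then DBU (0.3 equiv), 40 °C
Reagents that add atoms: carbon monoxide, [C-]#[O+]
Why: Oxidative addition of 7 to zerovalent palladium, CO insertion to the aroyl complex of divalent palladium, transmetalation from the copper acetylide of 6 and reductive elimination give ynone 8, whose former alkyne terminus is now the β-carbon of an alkynyl ketone; the carbinol hydroxyl adds to that carbon and protonation at the α-carbon gives vinylogous ester 9. The closest known reactions are the carbonylative Sonogashira coupling of aryl iodides and the base-mediated cyclisation of hydroxy ynones to 2-(acylmethylene)oxolanes, the aliphatic counterpart of the carbonylative flavone and aurone syntheses. The oxolane closes in the 5-exo-dig mode by forming the O–C bond to the carbon that becomes C7a of ring B. No stereocentre is created: the two carbinol-derived centres come unchanged from 6 because none of their bonds is broken, and the alkene geometry is of no consequence since it disappears in step 6. The step needs carbonylative rather than direct coupling and acetylide rather than alkoxide capture of the aroyl–palladium species; the electron-rich aryl iodide under CO and the far higher nucleophilicity of the copper acetylide over the hindered secondary alcohol should secure both. It also needs O-attack at the β-carbon, which the ynone polarisation and the four-atom tether secure, the 6-endo alternative being an anti-Michael addition.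

Step 5
Reactants: 9 (E)-2-[(4S,5R)-4-(3,5-dimethoxyphenyl)-5-(4-methoxyphenyl)oxolan-2-ylidene]-1-(4-methoxyphenyl)ethan-1-one; 10 N-methoxy-N-methylacetamide
Product: 11 2-[(4R,5R)-3-acetyl-4-(3,5-dimethoxyphenyl)-5-(4-methoxyphenyl)-4,5-dihydrofuran-2-yl]-1-(4-methoxyphenyl)ethan-1-one
Conditions: LDA (1.2 equiv), THF, −78 °C; then 10, −78 → 0 °C; NH4Cl (aq)
Reagents that add atoms: none
Why: γ-Acylation of a vinylogous ester: LDA removes a proton from the only acidic position (ring CH2 at C3, γ to the ketone) and the extended lithium enolate reacts at this carbon with the Weinreb amide, whose stable tetrahedral adduct prevents over-acylation, as β-alkoxy enone anions do when used as acetoacetate-dianion equivalents; the ring stereocentres are not involved.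

Step 6
Reactants: 11 2-[(4R,5R)-3-acetyl-4-(3,5-dimethoxyphenyl)-5-(4-methoxyphenyl)-4,5-dihydrofuran-2-yl]-1-(4-methoxyphenyl)ethan-1-one; 12 methyl chlorooxoacetate
Product: 14 methyl (2R,3R)-3-(3,5-dimethoxyphenyl)-4-hydroxy-7-(4-methoxybenzoyl)-2-(4-methoxyphenyl)-2,3-dihydro-1-benzofuran-6-carboxylate, via triketo ester 13 (not isolated)
Conditions: MgBr2·OEt2, i-Pr2NEt, CH2Cl2, 0 → 25 °C; then DBU, 25 °C; AcOH
Reagents that add atoms: none
Why: Soft-enolisation C-acylation of the doubly activated CH2 (magnesium enolate plus acid chloride), then intramolecular aldol condensation of the acetyl CH3 onto the very electrophilic α-keto ester carbonyl and tautomerisation to the phenol (polyketide-type aldol aromatisation); this fixes C4–OH, C5–H, C6–CO2Me and C7–aroyl of ring B without regiochemical choice.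

Step 7
Reactants: 14 methyl (2R,3R)-3-(3,5-dimethoxyphenyl)-4-hydroxy-7-(4-methoxybenzoyl)-2-(4-methoxyphenyl)-2,3-dihydro-1-benzofuran-6-carboxylate
Product: 15 methyl (2R,3R)-3-(3,5-dimethoxyphenyl)-4-methoxy-7-(4-methoxybenzoyl)-2-(4-methoxyphenyl)-2,3-dihydro-1-benzofuran-6-carboxylate
Conditions: MeI, K2CO3, DMF, 25 °C
Reagents that add atoms: iodomethane, CI
Why: Williamson O-methylation of the acidic phenol (para to the ketone); the methyl ether protects C4–OH through the organometallic and Lewis-acid steps.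

Step 8
Reactants: 15 methyl (2R,3R)-3-(3,5-dimethoxyphenyl)-4-methoxy-7-(4-methoxybenzoyl)-2-(4-methoxyphenyl)-2,3-dihydro-1-benzofuran-6-carboxylate; 16 3,5-dimethoxybenzyl chloride
Product: 17 γ-lactone (phthalide) of the ring-B dihydrobenzofuran: the former C7 ketone carbon (C7b) carries 4-methoxyphenyl, 3,5-dimethoxybenzyl and the lactone oxygen, closed onto the C6 carbonyl; (2R,3R), mixture of epimers at C7b
Conditions: Mg, THF, 0 °C (Grignard reagent from 16); then 15, THF, −40 → 0 °C; NH4Cl (aq)
Reagents that add atoms: none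
Why: Grignard addition to the diaryl ketone, the more electrophilic carbonyl, then lactonisation of the magnesium alkoxide onto the neighbouring ester (phthalide formation from 2-aroylbenzoates); the new quaternary centre is lost again in step 9.

Step 9
Reactants: 17 γ-lactone (phthalide), mixture of epimers at C7b
Product: 19 seven-membered ketone of dibenzo[a,d]cyclohepten-5-one type (7cR,8cR) in which ring A (3-OMe and 5-OMe) and ring B are joined by C8a=O and by C8b(H)=C7b(4-methoxyphenyl), via stilbene acid 18 (not isolated)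
Conditions: TFAA, TFA, CH2Cl2, 0 → 25 °C
Reagents that add atoms: none
Why: Acid-mediated ionisation of the tertiary, doubly benzylic lactone C–O bond and loss of a proton give the triarylethene acid, and mixed-anhydride Friedel–Crafts acylation at the position of the 3,5-dimethoxyphenyl ring ortho to the vinyl arm and para to OMe closes the seven-membered ring (dibenzosuberenone synthesis); the alkene isomers interconvert through the cation, and C7c/C8c are already in the thermodynamically preferred trans arrangement.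

Step 10
Reactants: 19 seven-membered ketone
Product: 20 ring-A 3-phenol of the seven-membered ketone (the 3-OH of ring A is hydrogen-bonded to C8a=O); (7cR,8cR)
Conditions: BCl3 (1.5 equiv), CH2Cl2, −78 → 0 °C; water
Reagents that add atoms: none
Why: Chelation-controlled mono-demethylation: BCl3 binds between the ketone oxygen and the only methoxy group ortho to it and chloride removes that methyl group alone (selective cleavage of ortho-methoxy aryl ketones).

Step 11
Reactants: 20 ring-A 3-phenol of the seven-membered ketone; 21 4-methoxybenzyl chloride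
Product: 22 ring-A 3-O-(4-methoxybenzyl) ether of the seven-membered ketone; (7cR,8cR)
Conditions: K2CO3, KI (cat.), DMF, 60 °C
Reagents that add atoms: none
Why: Williamson etherification of the hydrogen-bonded phenol; the benzyl group is not a protecting group but supplies C7a and its 4-methoxyphenyl ring.

Step 12
Reactants: 22 ring-A 3-O-(4-methoxybenzyl) ether of the seven-membered ketone
Product: 23 C8a hydrazone of 22 (E/Z mixture); (7cR,8cR)
Conditions: N2H4·H2O (excess), AcOH (cat.), n-BuOH, 110 °C
Reagents that add atoms: hydrazine, NN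
Why: Hydrazone formation of a hindered diaryl ketone under forcing, acid-catalysed conditions, as used for dibenzosuberenone itself.

Step 13
Reactants: 23 C8a hydrazone
Product: 25 heptamethyl ether bearing the 7a,8a-cis ring-A dihydrofuran; (7aR,8aS,7cR,8cR), via diazo compound 24 (not isolated)
Conditions: MnO2, CH2Cl2, 0 °C; filtration into Rh2(PTAD)4 (dirhodium tetrakis[(1-adamantyl)(phthalimido)acetate], 1 mol%, its enantiomer chosen for the 8aS configuration), CH2Cl2, −20 → 25 °C
Reagents that add atoms: none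
Why: Oxidation of the hydrazone to the diaryldiazomethane and rhodium-carbene 1,5-C–H insertion into the O–CH2Ar bond (enantioselective donor/donor carbene insertion giving 2,3-diaryl-2,3-dihydrobenzofurans); the chiral dirhodium carboxylate selects the face of the carbene carbon and so sets C8a (S), and the insertion is expected to be cis-selective as with acyclic diaryl carbenes, giving C7a (R).

Step 14
Reactants: 25 heptamethyl ether, 7a,8a-cis
Product: 26 heptamethyl ether of the target, 7a,8a-trans; (7aS,8aS,7cR,8cR)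
Conditions: TFA (5 equiv), CH2Cl2, 0 °C
Reagents that add atoms: none
Why: Acid-catalysed epimerisation of a 2-aryl-2,3-dihydrobenzofuran: reversible ionisation of the benzylic C7a–O bond (cation stabilised by the 4-methoxyphenyl group) and re-closure should give the thermodynamically favoured trans isomer, C8a remaining as set in step 13.

Step 15
Reactants: 26 heptamethyl ether of the target
Product: 27 target, CNP0325907.1
Conditions: BBr3 (3 equiv per OMe), CH2Cl2, −78 → 0 °C; MeOH, then water
Reagents that add atoms: none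
Why: Lewis-acid ether cleavage (SN2 at the methyl groups of the boron-coordinated ethers) removes all seven methyl groups, as used for permethylated oligostilbenes containing trans-dihydrobenzofurans; all four stereocentres are already in their thermodynamic arrangement.

**Compound list**

1 | 4'-methoxyacetophenone | CC(=O)c1ccc(OC)cc1 | starting material
2 | 1-bromo-3,5-dimethoxybenzene | COc1cc(Br)cc(OC)c1 | starting material
3 | 2-(3,5-dimethoxyphenyl)-1-(4-methoxyphenyl)ethan-1-one | COc1ccc(cc1)C(=O)Cc1cc(OC)cc(OC)c1 | intermediate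
4 | propargyl bromide | C#CCBr | starting material
5 | rac-2-(3,5-dimethoxyphenyl)-1-(4-methoxyphenyl)pent-4-yn-1-one | COc1ccc(cc1)C(=O)C(CC#C)c1cc(OC)cc(OC)c1 | intermediate
6 | (1R,2S)-2-(3,5-dimethoxyphenyl)-1-(4-methoxyphenyl)pent-4-yn-1-ol | O[C@@H](c1ccc(OC)cc1)[C@@H](CC#C)c1cc(OC)cc(OC)c1 | intermediate
7 | 4-iodoanisole | COc1ccc(I)cc1 | starting material
8 | (5S,6R)-5-(3,5-dimethoxyphenyl)-6-hydroxy-1,6-bis(4-methoxyphenyl)hex-2-yn-1-one | O[C@@H](c1ccc(OC)cc1)[C@@H](CC#CC(=O)c1ccc(OC)cc1)c1cc(OC)cc(OC)c1 | intermediate (not isolated)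
9 | (E)-2-[(4S,5R)-4-(3,5-dimethoxyphenyl)-5-(4-methoxyphenyl)oxolan-2-ylidene]-1-(4-methoxyphenyl)ethan-1-one | O1[C@@H](c2ccc(OC)cc2)[C@@H](C/C1=C\C(=O)c1ccc(OC)cc1)c1cc(OC)cc(OC)c1 | intermediate
10 | N-methoxy-N-methylacetamide | CC(=O)N(C)OC | starting material
11 | 2-[(4R,5R)-3-acetyl-4-(3,5-dimethoxyphenyl)-5-(4-methoxyphenyl)-4,5-dihydrofuran-2-yl]-1-(4-methoxyphenyl)ethan-1-one (drawn as the endocyclic enol ether tautomer) | O1[C@@H](c2ccc(OC)cc2)[C@@H](C(C(C)=O)=C1CC(=O)c1ccc(OC)cc1)c1cc(OC)cc(OC)c1 | intermediate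
12 | methyl chlorooxoacetate | COC(=O)C(Cl)=O | starting material
13 | methyl 3-[(4R,5R)-3-acetyl-4-(3,5-dimethoxyphenyl)-5-(4-methoxyphenyl)-4,5-dihydrofuran-2-yl]-4-(4-methoxyphenyl)-2,4-dioxobutanoate (epimers at C3) | O1[C@@H](c2ccc(OC)cc2)[C@@H](C(C(C)=O)=C1C(C(=O)c1ccc(OC)cc1)C(=O)C(=O)OC)c1cc(OC)cc(OC)c1 | intermediate (not isolated)
14 | methyl (2R,3R)-3-(3,5-dimethoxyphenyl)-4-hydroxy-7-(4-methoxybenzoyl)-2-(4-methoxyphenyl)-2,3-dihydro-1-benzofuran-6-carboxylate | O1[C@@H](c2ccc(OC)cc2)[C@@H](c2c(O)cc(C(=O)OC)c(C(=O)c3ccc(OC)cc3)c21)c1cc(OC)cc(OC)c1 | intermediate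
15 | methyl (2R,3R)-3-(3,5-dimethoxyphenyl)-4-methoxy-7-(4-methoxybenzoyl)-2-(4-methoxyphenyl)-2,3-dihydro-1-benzofuran-6-carboxylate | O1[C@@H](c2ccc(OC)cc2)[C@@H](c2c(OC)cc(C(=O)OC)c(C(=O)c3ccc(OC)cc3)c21)c1cc(OC)cc(OC)c1 | intermediate
16 | 3,5-dimethoxybenzyl chloride | COc1cc(CCl)cc(OC)c1 | starting material
17 | γ-lactone (phthalide) formed between the C6 carbonyl and C7b, which bears 4-methoxyphenyl and 3,5-dimethoxybenzyl; (2R,3R), epimers at C7b | O1[C@@H](c2ccc(OC)cc2)[C@@H](c2c(OC)cc3C(=O)OC(Cc4cc(OC)cc(OC)c4)(c4ccc(OC)cc4)c3c21)c1cc(OC)cc(OC)c1 | intermediate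
18 | (2R,3R)-7-[2-(3,5-dimethoxyphenyl)-1-(4-methoxyphenyl)ethenyl]-3-(3,5-dimethoxyphenyl)-4-methoxy-2-(4-methoxyphenyl)-2,3-dihydro-1-benzofuran-6-carboxylic acid (E/Z mixture) | O1[C@@H](c2ccc(OC)cc2)[C@@H](c2c(OC)cc(C(=O)O)c(C(=Cc3cc(OC)cc(OC)c3)c3ccc(OC)cc3)c21)c1cc(OC)cc(OC)c1 | intermediate (not isolated)
19 | seven-membered ketone: ring A (3-OMe and 5-OMe) and ring B joined by C8a=O and C8b(H)=C7b(4-methoxyphenyl); ring B with 4-OMe and the (7cR,8cR)-dihydrofuran | COc1ccc(C2=Cc3cc(OC)cc(OC)c3C(=O)c3cc(OC)c4c(c32)O[C@@H](c2ccc(OC)cc2)[C@@H]4c2cc(OC)cc(OC)c2)cc1 | intermediate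
20 | ring-A 3-phenol of 19; (7cR,8cR) | COc1ccc(C2=Cc3cc(OC)cc(O)c3C(=O)c3cc(OC)c4c(c32)O[C@@H](c2ccc(OC)cc2)[C@@H]4c2cc(OC)cc(OC)c2)cc1 | intermediate
21 | 4-methoxybenzyl chloride | COc1ccc(CCl)cc1 | starting material
22 | ring-A 3-O-(4-methoxybenzyl) ether of 20; (7cR,8cR) | COc1ccc(C2=Cc3cc(OC)cc(OCc5ccc(OC)cc5)c3C(=O)c3cc(OC)c4c(c32)O[C@@H](c2ccc(OC)cc2)[C@@H]4c2cc(OC)cc(OC)c2)cc1 | intermediate
23 | C8a hydrazone of 22 (E/Z mixture) | COc1ccc(C2=Cc3cc(OC)cc(OCc5ccc(OC)cc5)c3C(=NN)c3cc(OC)c4c(c32)O[C@@H](c2ccc(OC)cc2)[C@@H]4c2cc(OC)cc(OC)c2)cc1 | intermediate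
24 | C8a diazo compound from 23 | COc1ccc(C2=Cc3cc(OC)cc(OCc5ccc(OC)cc5)c3C(=[N+]=[N-])c3cc(OC)c4c(c32)O[C@@H](c2ccc(OC)cc2)[C@@H]4c2cc(OC)cc(OC)c2)cc1 | intermediate (not isolated)
25 | heptamethyl ether, 7a,8a-cis; (7aR,8aS,7cR,8cR) | COc1ccc(C2=Cc3cc(OC)cc4c3[C@H](c3cc(OC)c5c(c32)O[C@@H](c2ccc(OC)cc2)[C@@H]5c2cc(OC)cc(OC)c2)[C@H](c2ccc(OC)cc2)O4)cc1 | intermediate
26 | heptamethyl ether of the target; (7aS,8aS,7cR,8cR) | COc1ccc(C2=Cc3cc(OC)cc4c3[C@H](c3cc(OC)c5c(c32)O[C@@H](c2ccc(OC)cc2)[C@@H]5c2cc(OC)cc(OC)c2)[C@@H](c2ccc(OC)cc2)O4)cc1 | intermediate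
27 | CNP0325907.1; (7aS,8aS,7cR,8cR) | Oc1ccc(C2=Cc3cc(O)cc4c3[C@H](c3cc(O)c5c(c32)O[C@@H](c2ccc(O)cc2)[C@@H]5c2cc(O)cc(O)c2)[C@@H](c2ccc(O)cc2)O4)cc1 | target

**Step count and risks**

Total step count: 15. Longest linear sequence: 15 steps (from 1; all other building blocks are commercial).

Steps most likely to fail:

Step 6 (ring-B benzannulation). What may go wrong: O- instead of C-acylation of the magnesium enolate, or aldol closure of the acetyl group onto the aroyl ketone instead of the keto ester. Fallback: the ring is closed by a Michael addition instead of an aldol, setting out from 9. The lithium dienolate of 9 is acylated at the ring CH2 with 4,4-diethoxy-N-methoxy-N-methylbut-2-ynamide F3 (made from 3,3-diethoxyprop-1-yne, n-BuLi and N-methoxy-N-methylcarbamoyl chloride) to give ynone 1-[(4R,5R)-4-(3,5-dimethoxyphenyl)-5-(4-methoxyphenyl)-2-[2-(4-methoxyphenyl)-2-oxoethyl]-4,5-dihydrofuran-3-yl]-4,4-diethoxybut-2-yn-1-one F4. DBU then brings about 6-endo-dig Michael addition of the aroyl-activated CH2 onto the ynone and tautomerisation to the phenol, and aqueous HCl unmasks the aldehyde (2R,3R)-3-(3,5-dimethoxyphenyl)-4-hydroxy-7-(4-methoxybenzoyl)-2-(4-methoxyphenyl)-2,3-dihydro-1-benzofuran-6-carbaldehyde F5. Pinnick oxidation gives the corresponding 6-carboxylic acid F6, and MeI/K2CO3 methylates phenol and acid, rejoining the route at 15.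

Step 13 (carbene C–H insertion). What may go wrong: poor facial selectivity on the cyclic diaryl carbene, or carbene rearrangement and ylide pathways competing with insertion. Fallback: anionic ring closure with late separation, setting out from 22. LiTMP (THF, −78 °C) deprotonates the O–CH2Ar group and the carbanion adds to the ketone (5-exo-trig) to give the 8a-hydroxy dihydrobenzofuran F7. Ionic hydrogenation (Et3SiH, TFA, CH2Cl2) through the stabilised C8a cation or the derived benzofuran, with acid equilibration at C7a, gives the two 7a,8a-trans compounds, 26 and its (7aR,8aR,7cR,8cR) diastereomer F8. These are diastereomers because C7c/C8c are fixed and are separated by preparative HPLC, rejoining the route at 26 (the ring-A centres are then not set by a catalyst).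

Step 3 (enzymatic reduction). What may go wrong: no panel enzyme accepts the bulky diaryl ketone with anti selectivity, or racemisation of the substrate is too slow for a dynamic process. Fallback: small-molecule reduction plus inversion, setting out from 5. Noyori-type transfer hydrogenation with RuCl[(S,S)-TsDPEN](p-cymene) in HCO2H/Et3N, with dynamic kinetic resolution under Felkin control, gives the syn alcohol (1S,2S)-2-(3,5-dimethoxyphenyl)-1-(4-methoxyphenyl)pent-4-yn-1-ol F1. Mitsunobu reaction with 4-nitrobenzoic acid (PPh3, DIAD) inverts the carbinol centre to give (1R,2S)-2-(3,5-dimethoxyphenyl)-1-(4-methoxyphenyl)pent-4-yn-1-yl 4-nitrobenzoate F2, and K2CO3/MeOH releases 6.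

Further compounds
F1 | step 3 | (1S,2S)-2-(3,5-dimethoxyphenyl)-1-(4-methoxyphenyl)pent-4-yn-1-ol | O[C@H](c1ccc(OC)cc1)[C@@H](CC#C)c1cc(OC)cc(OC)c1
F2 | step 3 | (1R,2S)-2-(3,5-dimethoxyphenyl)-1-(4-methoxyphenyl)pent-4-yn-1-yl 4-nitrobenzoate | O=C(O[C@@H](c1ccc(OC)cc1)[C@@H](CC#C)c1cc(OC)cc(OC)c1)c1ccc(cc1)[N+](=O)[O-]
F3 | step 6 | 4,4-diethoxy-N-methoxy-N-methylbut-2-ynamide | CCOC(OCC)C#CC(=O)N(C)OC
F4 | step 6 | 1-[(4R,5R)-4-(3,5-dimethoxyphenyl)-5-(4-methoxyphenyl)-2-[2-(4-methoxyphenyl)-2-oxoethyl]-4,5-dihydrofuran-3-yl]-4,4-diethoxybut-2-yn-1-one | O1[C@@H](c2ccc(OC)cc2)[C@@H](C(C(=O)C#CC(OCC)OCC)=C1CC(=O)c1ccc(OC)cc1)c1cc(OC)cc(OC)c1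
F5 | step 6 | (2R,3R)-3-(3,5-dimethoxyphenyl)-4-hydroxy-7-(4-methoxybenzoyl)-2-(4-methoxyphenyl)-2,3-dihydro-1-benzofuran-6-carbaldehyde | O1[C@@H](c2ccc(OC)cc2)[C@@H](c2c(O)cc(C=O)c(C(=O)c3ccc(OC)cc3)c21)c1cc(OC)cc(OC)c1
F6 | step 6 | (2R,3R)-3-(3,5-dimethoxyphenyl)-4-hydroxy-7-(4-methoxybenzoyl)-2-(4-methoxyphenyl)-2,3-dihydro-1-benzofuran-6-carboxylic acid | O1[C@@H](c2ccc(OC)cc2)[C@@H](c2c(O)cc(C(=O)O)c(C(=O)c3ccc(OC)cc3)c21)c1cc(OC)cc(OC)c1
F7 | step 13 | 8a-hydroxy dihydrobenzofuran from anionic cyclisation of 22 (epimers at C7a and C8a; 7cR,8cR) | COc1ccc(C2=Cc3cc(OC)cc4c3C(O)(c3cc(OC)c5c(c32)O[C@@H](c2ccc(OC)cc2)[C@@H]5c2cc(OC)cc(OC)c2)C(c2ccc(OC)cc2)O4)cc1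
F8 | step 13 | (7aR,8aR,7cR,8cR) diastereomer of heptamethyl ether 26 | COc1ccc(C2=Cc3cc(OC)cc4c3[C@@H](c3cc(OC)c5c(c32)O[C@@H](c2ccc(OC)cc2)[C@@H]5c2cc(OC)cc(OC)c2)[C@H](c2ccc(OC)cc2)O4)cc1
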